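Everything rests on cutting C9–C10 and C7–C8 of the seven-membered ring B. C8 and C9, each bearing a methyl group and flanked by benzylic C7 and C10, map onto the α- and β-carbons of a chiral 5-alkoxybutenolide whose carbonyl and acetal carbons are the two latent methyls. In one flask a lithiated trimethoxyphenyl dithiane (ring A, C10 as acyl anion) adds to the butenolide and the enolate is benzylated by a silyl-protected syringyl bromide (C7, future dienone ring C), setting C8 and C9 from the acetal centre. The precursor set is therefore these three fragments; the spiro bond is left to a late phenol oxidation.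

Key step: step 7

Remark (labels): ring A = trimethoxybenzene ring, ring B = seven-membered carbocycle, ring C = dimethoxydienone ring; C7 = ring B CH2 on the spiro carbon, C8 and C9 = methyl-bearing carbons, C10 = benzoyloxy carbon; the target is (8R,9S,10R).
Remark (protecting group): the phenol is carried as a triisopropylsilyl ether, which is safer than a tert-butyldimethylsilyl ether toward NaBH4/MeOH at the para-formyl stage and toward LiAlH4 and LiEt3BH.
Remark (C10): in the target the C10 oxygen is syn to the C9 methyl (zigzag ring A–C10–C9–C8), whereas Felkin–Anh hydride delivery to the C10 ketone would give the anti (10S) epimer, so the ketone reduction is placed under catalyst control.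

Step 1
Reactants: 1 3,4,5-trimethoxybenzaldehyde
Product: 2 2-(3,4,5-trimethoxyphenyl)-1,3-dithiane
Conditions: HS(CH2)3SH, BF3·OEt2 (cat.), CH2Cl2, 0 °C to rt
Reagents that add atoms: propane-1,3-dithiol, SCCCS
Why: Lewis-acid-catalysed dithioacetalisation of an aromatic aldehyde is reliable, the electron-rich ring is inert under these conditions, and no stereocentre is formed.

Step 2
Reactants: 3 furfural
Product: 5 5-hydroxyfuran-2(5H)-one, via endoperoxide 4 (not isolated)
Conditions: O2, hν (visible), 3,7-bis(dimethylamino)phenothiazin-5-ium chloride (methylene blue, cat.), MeOH, rt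
Reagents that add atoms: oxygen, O=O
Why: Dye-sensitised photooxygenation, in which singlet oxygen adds [4+2] across the furan to give endoperoxide 4, methanol attacks its formyl group and fragmentation expels methyl formate to leave the racemic hydroxybutenolide.

Step 3
Reactants: 5 5-hydroxyfuran-2(5H)-one; 6 l-menthol
Product: 8 (5R)-5-(l-menthyloxy)furan-2(5H)-one, via 5S epimer 7 (not isolated)
Conditions: camphor-10-sulfonic acid (cat.), PhMe, reflux with azeotropic water removal; crystallisation from hexane, mother liquor re-equilibrated with acid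
Reagents that add atoms: none
Why: Acid-catalysed acetalisation of the lactol (Fischer-type glycosidation) gives both C5 epimers, which equilibrate through the ring oxocarbenium ion while only the 5R epimer crystallises, so the acetal stereocentre is set by crystallisation-induced epimerisation with l-menthol as the only chiral source.

Step 4
Reactants: 9 syringaldehyde
Product: 10 3,5-dimethoxy-4-(triisopropylsilyloxy)benzaldehyde
Conditions: TIPSCl, imidazole, DMF, rt
Reagents that add atoms: chlorotriisopropylsilane, CC(C)[Si](Cl)(C(C)C)C(C)C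
Why: Imidazole-mediated O-silylation of an acidic phenol is routine, and the bulky silyl group is chosen to survive the hydride reagents used later.

Step 5
Reactants: 10 3,5-dimethoxy-4-(triisopropylsilyloxy)benzaldehyde
Product: 11 [3,5-dimethoxy-4-(triisopropylsilyloxy)phenyl]methanol
Conditions: NaBH4, MeOH/THF, 0 °C
Reagents that add atoms: none
Why: Borohydride reduction of an aryl aldehyde is complete within minutes at 0 °C, after which the ring is electron-rich and the silyl ether is no longer activated toward cleavage.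

Step 6
Reactants: 11 [3,5-dimethoxy-4-(triisopropylsilyloxy)phenyl]methanol
Product: 12 3,5-dimethoxy-4-(triisopropylsilyloxy)benzyl bromide
Conditions: CBr4, PPh3, CH2Cl2, 0 °C; used at once
Reagents that add atoms: carbon tetrabromide, BrC(Br)(Br)Br
Why: Appel bromination converts the benzylic alcohol under neutral conditions that spare the silyl ether.

Step 7
Reactants: 2 2-(3,4,5-trimethoxyphenyl)-1,3-dithiane; 8 (5R)-5-(l-menthyloxy)furan-2(5H)-one; 12 3,5-dimethoxy-4-(triisopropylsilyloxy)benzyl bromide
Product: 15 (3R,4R,5R)-3-[3,5-dimethoxy-4-(triisopropylsilyloxy)benzyl]-5-(l-menthyloxy)-4-[2-(3,4,5-trimethoxyphenyl)-1,3-dithian-2-yl]dihydrofuran-2(3H)-one, via lithiated dithiane 13 (not isolated), via lithium enolate 14 (not isolated)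
Conditions: n-BuLi, THF, −30 °C; 8, −78 °C; 12, DMPU, −78 to −20 °C; aq. NH4Cl
Reagents that add atoms: none
Why: n-BuLi deprotonates 2 to the sulfur- and aryl-stabilised acyl-anion equivalent 13, which adds in a Michael sense to C4 of butenolide 8 to give lithium enolate 14 (C9–C10 bond), and 14 is then C-benzylated by bromide 12 in an SN2 step (C7–C8 bond). The closest known reaction type is the tandem conjugate addition–enolate alkylation of lithiated aryl dithioacetals with 5-alkoxyfuran-2(5H)-ones, used for dibenzylbutyrolactone lignans. No ring is closed; the two new bonds only attach ring A (through C10) and ring C (through C7) to the lactone. C9 is set by attack on the butenolide face opposite the C5 menthyloxy group, and C8 by alkylation of the planar enolate opposite the new, very bulky dithianyl group at C9, so both centres derive from the single acetal centre and should come out trans,trans. The step needs 1,4- instead of 1,2-addition, which the soft delocalised anion and the activated γ-alkoxy enoate secure at −78 °C, and two successive anti approaches, which the acetal substituent and then the C9 substituent secure. C-mono-alkylation is favoured by the reactive benzylic bromide with DMPU, by using no excess base, and by keeping the enolate below −20 °C so that it neither reverts nor eliminates.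

Step 8
Reactants: 15 (3R,4R,5R)-3-[3,5-dimethoxy-4-(triisopropylsilyloxy)benzyl]-5-(l-menthyloxy)-4-[2-(3,4,5-trimethoxyphenyl)-1,3-dithian-2-yl]dihydrofuran-2(3H)-one
Product: 17 (2R,3R)-2-[3,5-dimethoxy-4-(triisopropylsilyloxy)benzyl]-3-[2-(3,4,5-trimethoxyphenyl)-1,3-dithian-2-yl]butane-1,4-diol, via hydroxy aldehyde 16 (not isolated)
Conditions: LiAlH4, THF, 0 °C to rt; aq. NaOH work-up
Reagents that add atoms: none
Why: LiAlH4 reduction of the lactone to the primary alkoxide releases the hemiacetal, which loses menthoxide to aldehyde 16 and is reduced again (known reductive opening of 5-alkoxybutyrolactones), so both carbonyl-level carbons end as CH2OH without touching C8 or C9.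

Step 9
Reactants: 17 (2R,3R)-2-[3,5-dimethoxy-4-(triisopropylsilyloxy)benzyl]-3-[2-(3,4,5-trimethoxyphenyl)-1,3-dithian-2-yl]butane-1,4-diol
Product: 18 bis(methanesulfonate) of diol 17
Conditions: MsCl, Et3N, CH2Cl2, −20 °C; used without delay
Reagents that add atoms: methanesulfonyl chloride, CS(=O)(=O)Cl
Why: Sulfonylation with MsCl/Et3N (sulfene pathway) is fast on both primary hydroxyls at low temperature, so the bis-mesylate should form before a mono-sulfonate can cyclise to a tetrahydrofuran.

Step 10
Reactants: 18 bis(methanesulfonate) of diol 17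
Product: 19 2-{(2S,3R)-4-[3,5-dimethoxy-4-(triisopropylsilyloxy)phenyl]-3-methylbutan-2-yl}-2-(3,4,5-trimethoxyphenyl)-1,3-dithiane
Conditions: LiEt3BH, THF, 0 °C to rt
Reagents that add atoms: none
Why: SN2 hydride displacement of primary mesylates by the strongly nucleophilic LiEt3BH turns both CH2OMs groups into the C8 and C9 methyls fast enough to outrun participation by dithiane sulfur, and dithiane and silyl ether are inert to the reagent.

Step 11
Reactants: 19 2-{(2S,3R)-4-[3,5-dimethoxy-4-(triisopropylsilyloxy)phenyl]-3-methylbutan-2-yl}-2-(3,4,5-trimethoxyphenyl)-1,3-dithiane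
Product: 20 (2S,3R)-4-[3,5-dimethoxy-4-(triisopropylsilyloxy)phenyl]-2,3-dimethyl-1-(3,4,5-trimethoxyphenyl)butan-1-one
Conditions: Hg(ClO4)2, CaCO3, THF/H2O, 0 °C, short reaction time
Reagents that add atoms: water, O
Why: Mercury-assisted dithioacetal hydrolysis, in which thiophilic divalent mercury opens the dithiane and water captures the thionium ion, while the CaCO3 buffer keeps the medium neutral so that C9, now α to the aryl ketone, should not epimerise.

Step 12
Reactants: 20 (2S,3R)-4-[3,5-dimethoxy-4-(triisopropylsilyloxy)phenyl]-2,3-dimethyl-1-(3,4,5-trimethoxyphenyl)butan-1-one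
Product: 21 (1R,2S,3R)-4-[3,5-dimethoxy-4-(triisopropylsilyloxy)phenyl]-2,3-dimethyl-1-(3,4,5-trimethoxyphenyl)butan-1-ol
Conditions: 1-methyl-3,3-diphenyl-tetrahydro-1H,3H-pyrrolo[1,2-c][1,3,2]oxazaborole (0.5 equiv, the enantiomer that furnishes the 10R carbinol), BH3·SMe2, THF, −20 °C; MeOH quench
Reagents that add atoms: none
Why: Corey–Bakshi–Shibata reduction, in which the oxazaborolidine–borane complex binds the ketone with the aryl group as the large substituent and delivers hydride to the Si face of C10, should give the 10R carbinol under catalyst control against the weak Felkin–Anh bias of a small borane, and the non-basic medium leaves C9 intact.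

Step 13
Reactants: 21 (1R,2S,3R)-4-[3,5-dimethoxy-4-(triisopropylsilyloxy)phenyl]-2,3-dimethyl-1-(3,4,5-trimethoxyphenyl)butan-1-ol
Product: 22 (1R,2S,3R)-4-[3,5-dimethoxy-4-(triisopropylsilyloxy)phenyl]-2,3-dimethyl-1-(3,4,5-trimethoxyphenyl)butyl benzoate
Conditions: BzCl, pyridine, 4-(dimethylamino)pyridine (cat.), CH2Cl2, 0 °C to rt
Reagents that add atoms: benzoyl chloride, O=C(Cl)c1ccccc1
Why: Nucleophile-catalysed O-acylation of the secondary alcohol leaves the C10–O bond intact, so the benzoate forms with retention at C10.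

Step 14
Reactants: 22 (1R,2S,3R)-4-[3,5-dimethoxy-4-(triisopropylsilyloxy)phenyl]-2,3-dimethyl-1-(3,4,5-trimethoxyphenyl)butyl benzoate
Product: 23 (1R,2S,3R)-4-(4-hydroxy-3,5-dimethoxyphenyl)-2,3-dimethyl-1-(3,4,5-trimethoxyphenyl)butyl benzoate
Conditions: Bu4NF, AcOH, THF, 0 °C
Reagents that add atoms: none
Why: Fluoride-induced Si–O cleavage of an aryl silyl ether is fast at 0 °C, and the acetic acid buffer protonates the phenoxide so that the benzoate is not attacked.

Step 15
Reactants: 23 (1R,2S,3R)-4-(4-hydroxy-3,5-dimethoxyphenyl)-2,3-dimethyl-1-(3,4,5-trimethoxyphenyl)butyl benzoate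
Product: 25 CNP0201356.1 (8R,9S,10R), via aryloxyiodane 24 (not isolated)
Conditions: PhI(OCOCF3)2, CF3CH2OH, −40 °C; cold aq. NaHCO3 quench
Reagents that add atoms: none
Why: Oxidative phenol dearomatisation with a trivalent iodine reagent, in which ligand exchange gives aryloxyiodane 24, loss of iodobenzene leaves a phenoxonium ion stabilised by the two ortho methoxy groups, and its para carbon is attacked by the free ortho carbon of ring A (para to a methoxy group) in a seven-membered ipso spirocyclisation of the type known for phenolic dibenzylbutane lignans; the spiro carbon is not stereogenic because ring C is symmetric.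

Compound list
1 | 3,4,5-trimethoxybenzaldehyde | COc1cc(C=O)cc(OC)c1OC | starting material
2 | 2-(3,4,5-trimethoxyphenyl)-1,3-dithiane | COc1cc(C2SCCCS2)cc(OC)c1OC | intermediate
3 | furfural | O=Cc1ccco1 | starting material
4 | 2,3,7-trioxabicyclo[2.2.1]hept-5-ene-1-carbaldehyde (furfural endoperoxide) | O=CC12OOC(O1)C=C2 | intermediate
5 | 5-hydroxyfuran-2(5H)-one (racemic) | OC1OC(=O)C=C1 | intermediate
6 | l-menthol, (1R,2S,5R)-2-isopropyl-5-methylcyclohexan-1-ol | C[C@@H]1CC[C@H]([C@@H](C1)O)C(C)C | starting material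
7 | (5S)-5-(l-menthyloxy)furan-2(5H)-one | C[C@@H]1CC[C@H]([C@@H](C1)O[C@H]2OC(=O)C=C2)C(C)C | intermediate
8 | (5R)-5-(l-menthyloxy)furan-2(5H)-one | C[C@@H]1CC[C@H]([C@@H](C1)O[C@@H]2OC(=O)C=C2)C(C)C | intermediate
9 | syringaldehyde | COc1cc(C=O)cc(OC)c1O | starting material
10 | 3,5-dimethoxy-4-(triisopropylsilyloxy)benzaldehyde | COc1cc(C=O)cc(OC)c1O[Si](C(C)C)(C(C)C)C(C)C | intermediate
11 | [3,5-dimethoxy-4-(triisopropylsilyloxy)phenyl]methanol | COc1cc(CO)cc(OC)c1O[Si](C(C)C)(C(C)C)C(C)C | intermediate
12 | 3,5-dimethoxy-4-(triisopropylsilyloxy)benzyl bromide | BrCc1cc(OC)c(O[Si](C(C)C)(C(C)C)C(C)C)c(OC)c1 | intermediate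
13 | 2-lithio-2-(3,4,5-trimethoxyphenyl)-1,3-dithiane | [Li]C1(SCCCS1)c1cc(OC)c(OC)c(OC)c1 | intermediate
14 | lithium enolate of (4R,5R)-5-(l-menthyloxy)-4-[2-(3,4,5-trimethoxyphenyl)-1,3-dithian-2-yl]dihydrofuran-2(3H)-one | C[C@@H]1CC[C@H]([C@@H](C1)O[C@@H]2OC(O[Li])=C[C@H]2C3(SCCCS3)c4cc(OC)c(OC)c(OC)c4)C(C)C | intermediate
15 | (3R,4R,5R)-3-[3,5-dimethoxy-4-(triisopropylsilyloxy)benzyl]-5-(l-menthyloxy)-4-[2-(3,4,5-trimethoxyphenyl)-1,3-dithian-2-yl]dihydrofuran-2(3H)-one (trans,trans) | C[C@@H]1CC[C@H]([C@@H](C1)O[C@@H]2OC(=O)[C@H](Cc3cc(OC)c(O[Si](C(C)C)(C(C)C)C(C)C)c(OC)c3)[C@H]2C4(SCCCS4)c5cc(OC)c(OC)c(OC)c5)C(C)C | intermediate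
16 | (2R,3R)-3-[3,5-dimethoxy-4-(triisopropylsilyloxy)benzyl]-4-hydroxy-2-[2-(3,4,5-trimethoxyphenyl)-1,3-dithian-2-yl]butanal | OC[C@H](Cc1cc(OC)c(O[Si](C(C)C)(C(C)C)C(C)C)c(OC)c1)[C@H](C=O)C2(SCCCS2)c3cc(OC)c(OC)c(OC)c3 | intermediate
17 | (2R,3R)-2-[3,5-dimethoxy-4-(triisopropylsilyloxy)benzyl]-3-[2-(3,4,5-trimethoxyphenyl)-1,3-dithian-2-yl]butane-1,4-diol | OC[C@H](Cc1cc(OC)c(O[Si](C(C)C)(C(C)C)C(C)C)c(OC)c1)[C@H](CO)C2(SCCCS2)c3cc(OC)c(OC)c(OC)c3 | intermediate
18 | bis(methanesulfonate) of diol 17 | CS(=O)(=O)OC[C@H](Cc1cc(OC)c(O[Si](C(C)C)(C(C)C)C(C)C)c(OC)c1)[C@H](COS(C)(=O)=O)C2(SCCCS2)c3cc(OC)c(OC)c(OC)c3 | intermediate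
19 | 2-{(2S,3R)-4-[3,5-dimethoxy-4-(triisopropylsilyloxy)phenyl]-3-methylbutan-2-yl}-2-(3,4,5-trimethoxyphenyl)-1,3-dithiane | C[C@H](Cc1cc(OC)c(O[Si](C(C)C)(C(C)C)C(C)C)c(OC)c1)[C@H](C)C2(SCCCS2)c3cc(OC)c(OC)c(OC)c3 | intermediate
20 | (2S,3R)-4-[3,5-dimethoxy-4-(triisopropylsilyloxy)phenyl]-2,3-dimethyl-1-(3,4,5-trimethoxyphenyl)butan-1-one | C[C@H](Cc1cc(OC)c(O[Si](C(C)C)(C(C)C)C(C)C)c(OC)c1)[C@H](C)C(=O)c2cc(OC)c(OC)c(OC)c2 | intermediate
21 | (1R,2S,3R)-4-[3,5-dimethoxy-4-(triisopropylsilyloxy)phenyl]-2,3-dimethyl-1-(3,4,5-trimethoxyphenyl)butan-1-ol | C[C@H](Cc1cc(OC)c(O[Si](C(C)C)(C(C)C)C(C)C)c(OC)c1)[C@H](C)[C@@H](O)c2cc(OC)c(OC)c(OC)c2 | intermediate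
22 | (1R,2S,3R)-4-[3,5-dimethoxy-4-(triisopropylsilyloxy)phenyl]-2,3-dimethyl-1-(3,4,5-trimethoxyphenyl)butyl benzoate | C[C@H](Cc1cc(OC)c(O[Si](C(C)C)(C(C)C)C(C)C)c(OC)c1)[C@H](C)[C@@H](OC(=O)c2ccccc2)c3cc(OC)c(OC)c(OC)c3 | intermediate
23 | (1R,2S,3R)-4-(4-hydroxy-3,5-dimethoxyphenyl)-2,3-dimethyl-1-(3,4,5-trimethoxyphenyl)butyl benzoate | C[C@H](Cc1cc(OC)c(O)c(OC)c1)[C@H](C)[C@@H](OC(=O)c2ccccc2)c3cc(OC)c(OC)c(OC)c3 | intermediate
24 | aryloxy(phenyl)iodanyl trifluoroacetate of phenol 23 | C[C@H](Cc1cc(OC)c(OI(OC(=O)C(F)(F)F)c2ccccc2)c(OC)c1)[C@H](C)[C@@H](OC(=O)c3ccccc3)c4cc(OC)c(OC)c(OC)c4 | intermediate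
25 | CNP0201356.1, (7R,8S,9R)-2,3,3',4,5'-pentamethoxy-7,8-dimethyl-4'-oxo-6,7,8,9-tetrahydrospiro[benzo[7]annulene-5,1'-cyclohexa[2,5]dien]-9-yl benzoate (8R,9S,10R in the labels used here) | COC1=CC2(C=C(OC)C1=O)C[C@@H](C)[C@H](C)[C@@H](OC(=O)c1ccccc1)c1cc(OC)c(OC)c(OC)c12 | target

Total step count: 15.
Longest linear sequence: 12 steps (steps 4 to 15, from syringaldehyde 9).

Steps most likely to fail

Step 15. The phenoxonium ion may lose a proton from C7 to a quinone methide, be captured by solvent, or ring A and the product may be over-oxidised before the seven-membered closure takes place. The fallback sets out from phenol 23 and separates oxidation from C–C bond formation. Oxidation with PhI(OAc)2 in MeOH at 0 °C should stop at the solvent-trapped quinol ether, (1R,2S,3R)-2,3-dimethyl-4-(1,3,5-trimethoxy-4-oxocyclohexa-2,5-dien-1-yl)-1-(3,4,5-trimethoxyphenyl)butyl benzoate F1. After removal of the oxidant, BF3·OEt2 in CH2Cl2 at −78 °C should ionise the C1 methoxy group of F1 and regenerate the same cation with no oxidant or nucleophilic solvent present. Ring A should then close the spiro ring, and the fallback comes back to the route at 25.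

Step 12. Facial selectivity may be poor because catalyst control and the substrate's Felkin–Anh bias oppose each other, and the α-branched ketone may be reduced slowly. The fallback sets out from ketone 20 and uses the substrate bias instead of fighting it. LiB(s-Bu)3H in THF at −78 °C should give the Felkin–Anh product, (1S,2S,3R)-4-[3,5-dimethoxy-4-(triisopropylsilyloxy)phenyl]-2,3-dimethyl-1-(3,4,5-trimethoxyphenyl)butan-1-ol F2. Mitsunobu esterification of F2 (PhCO2H, PPh3, diisopropyl azodicarboxylate, PhMe, 0 °C) should then install the benzoate with inversion at C10. The fallback comes back to the route at 22; the apolar solvent and low temperature are chosen to suppress ionisation of the electron-rich benzylic centre.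

Step 10. Hydride displacement may be overtaken by cyclisation, either through attack of a dithiane sulfur on the C8 mesylate (five-membered sulfonium ion) or through S–O cleavage followed by tetrahydrofuran closure. The fallback sets out from bis-mesylate 18 and replaces the hydride SN2 step by a soft nucleophile followed by radical reduction. PhSeNa (from PhSeSePh and NaBH4, EtOH/THF, rt) should displace both mesylates to give 2-{(2S,3R)-3-[3,5-dimethoxy-4-(triisopropylsilyloxy)benzyl]-1,4-bis(phenylselanyl)butan-2-yl}-2-(3,4,5-trimethoxyphenyl)-1,3-dithiane F3. Bu3SnH with 2,2'-azobis(2-methylpropionitrile) in PhH at 80 °C should then cleave both C–Se bonds to C–H much faster than it attacks the dithiane. The fallback comes back to the route at 19.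

Further compounds
F1 | step 15 | (1R,2S,3R)-2,3-dimethyl-4-(1,3,5-trimethoxy-4-oxocyclohexa-2,5-dien-1-yl)-1-(3,4,5-trimethoxyphenyl)butyl benzoate | COC1=CC(OC)(C[C@@H](C)[C@H](C)[C@@H](OC(=O)c2ccccc2)c2cc(OC)c(OC)c(OC)c2)C=C(OC)C1=O
F2 | step 12 | (1S,2S,3R)-4-[3,5-dimethoxy-4-(triisopropylsilyloxy)phenyl]-2,3-dimethyl-1-(3,4,5-trimethoxyphenyl)butan-1-ol | C[C@H](Cc1cc(OC)c(O[Si](C(C)C)(C(C)C)C(C)C)c(OC)c1)[C@H](C)[C@H](O)c2cc(OC)c(OC)c(OC)c2
F3 | step 10 | 2-{(2S,3R)-3-[3,5-dimethoxy-4-(triisopropylsilyloxy)benzyl]-1,4-bis(phenylselanyl)butan-2-yl}-2-(3,4,5-trimethoxyphenyl)-1,3-dithiane | c1ccccc1[Se]C[C@H](Cc2cc(OC)c(O[Si](C(C)C)(C(C)C)C(C)C)c(OC)c2)[C@H](C[Se]c3ccccc3)C4(SCCCS4)c5cc(OC)c(OC)c(OC)c5
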